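**Retrosynthetic overview**

1. The target is numbered as a 1,7-dioxaspiro[4.4]nonane: ring A is the O7 lactone (C5, C6, O7, C8, C9) and ring B the O1 lactone (O1, C2, C3, C4, C5). Ring A is disconnected by shifting O7 from C6 onto the carboxyl on C4, which gives a cis-fused δ-lactone (temporary ring C: C4, its carboxyl carbon, O7, C8, C9, C5) and a C6 ethyl ester.
2. The C3 hydroxyl (directed hydride reduction) and the C4 hydroxyl (enolate hydroxylation) are removed back to the 3-hydroxybutenolide (enol) form of ring B; ring C makes both enter with the required configuration.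
3. Key disconnection C5–C9: ring C closes by SN2 attack of C5 on a CH2Cl group. The enabling feature is that C5 is both α to the C6 ester and γ (through C4=C3) to the enol-lactone system of ring B, so C5–H is acidic and C5 is planar in the dianion. The carboxyl on C4 lies 1,5 to C9 and can hold the C8 oxygen as an ester tether, so both C5 epimers converge and C8 sets C5.
4. Ring B comes from aldol-lactonisation of a mixed oxalacetate with ethyl glyoxylate, the oxalacetate from a crossed Claisen condensation of the chlorohydrin acetate with diethyl oxalate, and the chlorohydrin from (R)-epichlorohydrin and a C9 Grignard reagent.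
5. Order of ring formation: ring B (step 4), temporary ring C (step 5), ring A with loss of ring C (step 8).

Key step: step 5

Remark: the locants in the Why lines (O1, C2–C9, O7) are those of the target skeleton; the hydroxybutenolide of step 4 is used as the mixture of its two C5 epimers.

**Route**

Step 1
Reactants: 1 9-bromonon-1-ene; 2 (R)-epichlorohydrin
Product: 4 (2R)-1-chlorododec-11-en-2-ol, via non-8-en-1-ylmagnesium bromide 3 (not isolated)
Conditions: Mg, THF, 40 °C; then 2, CuI (10 mol%), THF, −30 → 0 °C; 1 M HCl
Reagents that add atoms: none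
Why: CuI-catalysed Grignard opening of the epoxide (SN2 at the unsubstituted epoxide carbon) leaves the chloromethyl group and the stereocenter of 2 untouched, so the (R) centre of 2 becomes C8 of the target.

Step 2
Reactants: 4 (2R)-1-chlorododec-11-en-2-ol; 5 acetic anhydride
Product: 6 (2R)-1-chlorododec-11-en-2-yl acetate
Conditions: pyridine, DMAP (5 mol%), CH2Cl2, 0 °C → rt
Reagents that add atoms: none
Why: DMAP-catalysed O-acylation of the secondary alcohol proceeds without change at the stereocenter and brings in the two carbons that become C4 and its carboxyl group.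

Step 3
Reactants: 6 (2R)-1-chlorododec-11-en-2-yl acetate; 7 diethyl oxalate
Product: 8 4-[(2R)-1-chlorododec-11-en-2-yl] 1-ethyl 2-oxobutanedioate
Conditions: LiN(SiMe3)2 (1.05 equiv), THF, −78 °C; added to 7 (2 equiv), THF, −78 °C; AcOH quench
Reagents that add atoms: none
Why: Crossed Claisen condensation of the lithium ester enolate with non-enolisable diethyl oxalate (inverse addition, the tetrahedral adduct persists at −78 °C) should give the oxalacetate, while C-alkylation of this enolate by its own chloride would be a disfavoured 5-(enolendo)-exo-tet closure; the stereocenter is not involved.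

Step 4
Reactants: 8 4-[(2R)-1-chlorododec-11-en-2-yl] 1-ethyl 2-oxobutanedioate; 9 ethyl glyoxylate
Product: 10 3-[(2R)-1-chlorododec-11-en-2-yl] 2-ethyl 4-hydroxy-5-oxo-2,5-dihydrofuran-2,3-dicarboxylate (both epimers at the ring CH)
Conditions: Et3N (20 mol%), CH2Cl2, 0 °C → rt; then TsOH·H2O (25 mol%), rt
Reagents that add atoms: none
Why: Amine-catalysed aldol addition of the active methylene of 8 to the glyoxylate aldehyde, followed by 5-exo-trig lactonisation of the new hydroxyl onto the α-keto ester (the classical oxalacetate-aldehyde ketolactone synthesis), builds ring B in its enol form; the new stereocenter (C5) forms without control, which does not matter because step 5 erases it.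

Step 5
Reactants: 10 3-[(2R)-1-chlorododec-11-en-2-yl] 2-ethyl 4-hydroxy-5-oxo-2,5-dihydrofuran-2,3-dicarboxylate
Product: 12 ethyl (6R,7aS)-6-(dec-9-en-1-yl)-3-hydroxy-2,4-dioxo-6,7-dihydro-2H-furo[3,2-c]pyran-7a(4H)-carboxylate, via dilithium dianion 11 (not isolated)
Conditions: LiN(iPr)2 (2.2 equiv), THF–DMPU, −78 °C; NaI (20 mol%), −78 °C → rt; 1 M HCl
Reagents that add atoms: none
Why: LiN(iPr)2 removes first the enol proton and then the C5 hydrogen, so both C5 epimers of 10 give the same planar dianion 11, whose ester-enolate carbon C5 displaces chloride from C9 in an SN2 reaction that forms the C5–C9 bond. The closest known reaction type is the γ-alkylation of β-keto-ester dianions in its intramolecular, lactone-forming variant. The one ring closed is the six-membered δ-lactone (ring C), by a 6-(enolexo)-exo-tet closure through the ester tether on the C4 carboxyl. The new quaternary stereocenter C5 is controlled by C8: the tether arches over the C4–C5 bond on the side of the CO2Et group at C5, and the dec-9-enyl chain on C8 can take the outward pseudo-equatorial position only when C9 adds to the face that gives (5S), whereas the other face would press the chain against CO2Et in a 1,3-diaxial contact. The step needs alkylation at C5 and not at the enolate carbon C4 (five-membered ring); this should be secured because the last-formed ester-enolate carbon of the dianion is by far its most nucleophilic site and because lithium chelation between the enolate oxygen and the tether carbonyl turns the alkoxy arm toward C5.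

Step 6
Reactants: 12 ethyl (6R,7aS)-6-(dec-9-en-1-yl)-3-hydroxy-2,4-dioxo-6,7-dihydro-2H-furo[3,2-c]pyran-7a(4H)-carboxylate
Product: 13 ethyl (3aS,6R,7aS)-6-(dec-9-en-1-yl)-3a-hydroxy-2,3,4-trioxohexahydro-7aH-furo[3,2-c]pyran-7a-carboxylate
Conditions: 3-phenyl-2-(phenylsulfonyl)oxaziridine (1.2 equiv), Et3N (20 mol%), CH2Cl2, −20 → 0 °C
Reagents that add atoms: 3-phenyl-2-(phenylsulfonyl)oxaziridine, O=S(=O)(N1OC1c1ccccc1)c1ccccc1
Why: Davis oxidation of the amine-generated enolate of this β-keto-ester-type enol should place oxygen on C4 only from the face anti to C9, because the δ-lactone must stay cis-fused to the nearly planar five-membered ring (a trans fusion is highly strained), which sets C4 as required, and the isolated alkene is inert to this oxidant.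

Step 7
Reactants: 13 ethyl (3aS,6R,7aS)-6-(dec-9-en-1-yl)-3a-hydroxy-2,3,4-trioxohexahydro-7aH-furo[3,2-c]pyran-7a-carboxylate
Product: 14 ethyl (3R,3aR,6R,7aS)-6-(dec-9-en-1-yl)-3,3a-dihydroxy-2,4-dioxohexahydro-7aH-furo[3,2-c]pyran-7a-carboxylate
Conditions: NaBH(OAc)3, MeCN–AcOH, −20 °C
Reagents that add atoms: none
Why: Hydroxyl-directed hydride delivery (Saksena–Evans reduction with triacetoxyborohydride) to the activated C3 ketone from the face of the C4 hydroxyl, which is also the convex face of the bicycle, should give the trans-3,4-diol (C3 R), while lactones, ester and alkene stay untouched.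

Step 8
Reactants: 14 ethyl (3R,3aR,6R,7aS)-6-(dec-9-en-1-yl)-3,3a-dihydroxy-2,4-dioxohexahydro-7aH-furo[3,2-c]pyran-7a-carboxylate
Product: 16 (3R,4R,5S,8R)-8-(dec-9-en-1-yl)-3,4-dihydroxy-2,6-dioxo-1,7-dioxaspiro[4.4]nonane-4-carboxylic acid, via seco hydroxy acid 15 (not isolated)
Conditions: 2 M HCl–1,4-dioxane (1:1), 60 °C; evaporation, toluene azeotrope
Reagents that add atoms: water, O
Why: Acid-catalysed hydrolysis of the δ-lactone and Fischer-type lactonisation of the freed C8 hydroxyl onto the C6 ethyl ester (overall a translactonisation from the six-membered to the more stable five-membered lactone) should close ring A, remove ring C and set the C4 carboxyl free without touching a stereocenter.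

**Compound list**

1 | 9-bromonon-1-ene | C=CCCCCCCCBr | starting material
2 | (R)-epichlorohydrin, (2R)-2-(chloromethyl)oxirane | ClC[C@H]1CO1 | starting material
3 | non-8-en-1-ylmagnesium bromide | C=CCCCCCCC[Mg]Br | intermediate (not isolated)
4 | (2R)-1-chlorododec-11-en-2-ol | C=CCCCCCCCC[C@@H](O)CCl | intermediate
5 | acetic anhydride | CC(=O)OC(C)=O | starting material
6 | (2R)-1-chlorododec-11-en-2-yl acetate | C=CCCCCCCCC[C@@H](OC(C)=O)CCl | intermediate
7 | diethyl oxalate | CCOC(=O)C(=O)OCC | starting material
8 | 4-[(2R)-1-chlorododec-11-en-2-yl] 1-ethyl 2-oxobutanedioate | C=CCCCCCCCC[C@@H](OC(=O)CC(=O)C(=O)OCC)CCl | intermediate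
9 | ethyl glyoxylate | CCOC(=O)C=O | starting material
10 | 3-[(2R)-1-chlorododec-11-en-2-yl] 2-ethyl 4-hydroxy-5-oxo-2,5-dihydrofuran-2,3-dicarboxylate, both epimers at ring C2 (C5 of the target) | C=CCCCCCCCC[C@@H](OC(=O)C1=C(O)C(=O)OC1C(=O)OCC)CCl | intermediate
11 | dilithium dianion of 10 (enolate oxygen on C3 of the target, ester enolate at C5/C6) | [Li+].[Li+].C=CCCCCCCCC[C@@H](OC(=O)C1=C([O-])C(=O)OC1=C([O-])OCC)CCl | intermediate (not isolated)
12 | ethyl (6R,7aS)-6-(dec-9-en-1-yl)-3-hydroxy-2,4-dioxo-6,7-dihydro-2H-furo[3,2-c]pyran-7a(4H)-carboxylate | C=CCCCCCCCC[C@@H]1C[C@@]2(OC(=O)C(O)=C2C(=O)O1)C(=O)OCC | intermediate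
13 | ethyl (3aS,6R,7aS)-6-(dec-9-en-1-yl)-3a-hydroxy-2,3,4-trioxohexahydro-7aH-furo[3,2-c]pyran-7a-carboxylate (cis-fused) | C=CCCCCCCCC[C@@H]1C[C@@]2(OC(=O)C(=O)[C@]2(O)C(=O)O1)C(=O)OCC | intermediate
14 | ethyl (3R,3aR,6R,7aS)-6-(dec-9-en-1-yl)-3,3a-dihydroxy-2,4-dioxohexahydro-7aH-furo[3,2-c]pyran-7a-carboxylate | C=CCCCCCCCC[C@@H]1C[C@@]2(OC(=O)[C@H](O)[C@]2(O)C(=O)O1)C(=O)OCC | intermediate
15 | (2S,3R,4R)-2-(ethoxycarbonyl)-3,4-dihydroxy-2-[(2R)-2-hydroxydodec-11-en-1-yl]-5-oxooxolane-3-carboxylic acid | C=CCCCCCCCC[C@@H](O)C[C@@]1(OC(=O)[C@H](O)[C@]1(O)C(=O)O)C(=O)OCC | intermediate (not isolated)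
16 | (3R,4R,5S,8R)-8-(dec-9-en-1-yl)-3,4-dihydroxy-2,6-dioxo-1,7-dioxaspiro[4.4]nonane-4-carboxylic acid | C=CCCCCCCCC[C@@H]1C[C@@]2(OC(=O)[C@H](O)[C@]2(O)C(=O)O)C(=O)O1 | target

**Step count and risks**

Total step count: 8. Longest linear sequence: 8 steps (1 → 4 → 6 → 8 → 10 → 12 → 13 → 14 → 16).

The three steps most likely to fail, riskiest first:

Step 5 may fail through alkylation at the enolate carbon C4 (five-membered ring), or through decay of the dianion before the slow displacement at the β-oxygenated chloromethyl carbon. The fallback makes the C5–C9 bond without the tether. It sets out from 4, which K2CO3 in MeOH should close to (R)-2-(dec-9-en-1-yl)oxirane F1. Commercial diethyl oxalacetate and 9, under the conditions of step 4, should give diethyl 4-hydroxy-5-oxo-2,5-dihydrofuran-2,3-dicarboxylate F2. Its dianion (LiN(iPr)2, 2.2 equiv) should open F1 at the CH2 terminus with BF3·OEt2 at −78 °C, and the C8 alkoxide should lactonise onto the C6 ester to give the spiro enol lactone F3. F3 forms as both C5 epimers because nothing controls that centre here, so they are separated by chromatography. The (5S) epimer is hydroxylated and reduced as in steps 6 and 7, giving the spiro trione F4 and then the spiro diol ethyl ester F5; the facial selectivity of these two steps is no longer enforced by ring C. Hydrolysis of the ethyl ester (2 M HCl–1,4-dioxane, 60 °C) comes back to the route at 16.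

Step 6 may fail because the stabilised enolate is too weak a nucleophile for the oxaziridine, or because it adds to the sulfonylimine that the oxidant sets free. The fallback brings the oxygen in as an acetate and sets out from 12. PhI(OAc)2 (a trivalent iodine reagent) in AcOH should acetoxylate C4 to the acetoxy trione F6, with the same cis ring fusion. NaBH4 at −78 °C should reduce the C3 ketone from the convex face to the hydroxy acetate F7. The conditions of step 8 then hydrolyse the acetate together with the δ-lactone and come back to the route at 16.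

Step 8 may fail through incomplete acyl migration or through equilibration among isomeric lactones in aqueous acid. The fallback does the migration without water and sets out from 14. HCl in dry MeOH should open the δ-lactone to its methyl ester, whose free C8 hydroxyl lactonises onto the C6 ethyl ester to give the spiro bis-lactone methyl ester F8. LiI in EtOAc at reflux should then cleave the methyl ester by SN2 attack at the methyl group, and acidification comes back to the route at 16.

Further compounds
F1 | step 5 | (R)-2-(dec-9-en-1-yl)oxirane | C=CCCCCCCCC[C@@H]1CO1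
F2 | step 5 | diethyl 4-hydroxy-5-oxo-2,5-dihydrofuran-2,3-dicarboxylate (racemic) | CCOC(=O)C1OC(=O)C(O)=C1C(=O)OCC
F3 | step 5 | ethyl (8R)-8-(dec-9-en-1-yl)-3-hydroxy-2,6-dioxo-1,7-dioxaspiro[4.4]non-3-ene-4-carboxylate (both C5 epimers) | C=CCCCCCCCC[C@@H]1CC2(OC(=O)C(O)=C2C(=O)OCC)C(=O)O1
F4 | step 5 | ethyl (4S,5S,8R)-8-(dec-9-en-1-yl)-4-hydroxy-2,3,6-trioxo-1,7-dioxaspiro[4.4]nonane-4-carboxylate | C=CCCCCCCCC[C@@H]1C[C@@]2(OC(=O)C(=O)[C@]2(O)C(=O)OCC)C(=O)O1
F5 | step 5 | ethyl (3R,4R,5S,8R)-8-(dec-9-en-1-yl)-3,4-dihydroxy-2,6-dioxo-1,7-dioxaspiro[4.4]nonane-4-carboxylate | C=CCCCCCCCC[C@@H]1C[C@@]2(OC(=O)[C@H](O)[C@]2(O)C(=O)OCC)C(=O)O1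
F6 | step 6 | ethyl (3aS,6R,7aS)-3a-acetoxy-6-(dec-9-en-1-yl)-2,3,4-trioxohexahydro-7aH-furo[3,2-c]pyran-7a-carboxylate | C=CCCCCCCCC[C@@H]1C[C@@]2(OC(=O)C(=O)[C@]2(OC(C)=O)C(=O)O1)C(=O)OCC
F7 | step 6 | ethyl (3R,3aR,6R,7aS)-3a-acetoxy-6-(dec-9-en-1-yl)-3-hydroxy-2,4-dioxohexahydro-7aH-furo[3,2-c]pyran-7a-carboxylate | C=CCCCCCCCC[C@@H]1C[C@@]2(OC(=O)[C@H](O)[C@]2(OC(C)=O)C(=O)O1)C(=O)OCC
F8 | step 8 | methyl (3R,4R,5S,8R)-8-(dec-9-en-1-yl)-3,4-dihydroxy-2,6-dioxo-1,7-dioxaspiro[4.4]nonane-4-carboxylate | C=CCCCCCCCC[C@@H]1C[C@@]2(OC(=O)[C@H](O)[C@]2(O)C(=O)OC)C(=O)O1
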